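## Structural features

CNP0208728.2 is a C20 labdane-type diterpenoid, (5S,8R,9S,10S,13S)-9α,13-epoxy-8β-hydroxy-7-oxolabdan-15,16-olide (lactone carbonyl C15, lactone oxygen on C16). Four rings form a dispiro chain: the trans-decalin (rings A and B), a tetrahydrofuran (ring C: C9, C11, C12, C13, O) spiro-fused to ring B at C9, and a γ-lactone (ring D) spiro-fused to ring C at C13. Ring A carries the C4 gem-dimethyl group and is fused to ring B through C5 (α-H) and C10 (β-methyl). Ring B holds three contiguous oxidised carbons: the C7 ketone, the C8 tertiary carbinol (8β-OH axial, 8α-methyl) and the spiro ether carbon C9 (9α-O axial, C11 β). C8, C9 and C10 are therefore three adjacent fully substituted stereocentres, with the two oxygens trans-diaxial. The fifth stereocentre, C13, lies two methylene groups away from this block and has to distinguish two very similar arms (CH2C=O and CH2O). Fragile elements are the tertiary α-ketol at C7/C8 (enolisable at C6, prone to ketol shifts in base or acid) and the β-alkoxy lactone, which can reopen ring C by retro-conjugate addition. The real difficulty is the crowded C8–C9–C10 triad with the correct oxygen faces, together with the remote C13 centre. The key step exploits that rings A and B, with the C4 gem-dimethyl group, the C10 methyl, an oxygen on C8 and a carbon (C11) on C9, are the direct image of an all-chair fold of a geranyl chain ending in a β-keto ester.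

## Logic of the disconnections

17 to 16: no skeletal bond is cut; only the oxidation level at C7 changes. The α-ketol is the most base-sensitive part of 17, so it is created last. The forward step must oxidise a secondary alcohol next to a tertiary one without cleaving C7–C8 and without base.

16 to 15: the O–C13 bond of ring C is cut, since a β-alkoxy lactone is the retron of a conjugate addition. This removes ring C, the spiro centre C13 and its stereochemistry, leaving a flat butenolide. The forward step needs the 9α-hydroxyl (5-exo) to close in preference to the 8β-hydroxyl (6-exo), and needs control or equilibration at C13.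

15 to 12 and 13 (through 14): the C12–C13 bond between the side chain and the butenolide is cut. The four lactone carbons then come from one small building block, and the side chain on the decalin shrinks to a vinyl group acting as a latent C12 nucleophile. The forward step needs terminal hydroboration next to the quaternary C9 and a coupling mild enough for a butenolide and three free hydroxyls.

12 to 11: the C8–C17 bond is cut. A methyl nucleophile adding to a C8 ketone from the α face gives exactly the 8β-hydroxy-8α-methyl arrangement, and the cut removes one of the three contiguous quaternary centres. The forward step needs α-face delivery and a substrate with no second carbonyl, which is why C11 is already a vinyl carbon at this stage.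

11 to 9 (through 10): the C7–O bond is cut. Because C9 is quaternary, the C8 ketone can enolise only toward C7, so a C7=C8 silyl enol ether carries the regiochemistry. The forward step must oxidise the enol ether and leave the vinyl group alone.

9 to 8 to 7: the C11=C12 double bond is cut and C11 is returned to the ester level. C11 is the ester carbon delivered by the cyclisation, so it must pass through the aldehyde. Keeping C8 as an enol ether during these steps avoids any β-keto or β-hydroxy aldehyde that could fragment. The forward steps need a partial reduction of a hindered ester and a methylenation next to a quaternary carbon.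

7 to 6 to 5: the two O–Si bonds are removed, then the C9–O bond is cut. An enolate flanked by ketone and ester is the natural site for electrophilic oxygen, and the cut removes the first quaternary carbinol. The forward step needs attack on the α face, which the axial C10 methyl should enforce.

5 to 4: the C4–C5 and C9–C10 bonds are cut, opening both carbocycles and removing three stereocentres at once. The forward step must fold the chain chair–chair, start by protonation at C3 on one enantiotopic face, and end by C-alkylation of the enol at C9. 4 is kept with its β-keto ester free: a silyl enol ether would be protonated by the chiral acid before the alkene, so masking would not improve the precursor.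

4 to 1 and 2: the bond between the terminal carbon of the acetoacetate unit and the allylic carbon is cut (C6–C7 in labdane numbering). Both pieces are commodity chemicals. The forward step needs alkylation at the terminal rather than the central carbon, which the dianion provides.

## Other disconnections considered

Alternative 1: The cut removes the two carbon–carbon bonds of ring D at the spiro carbon, C13–C14 and C15–C16. It leads back to the exocyclic enol ether A1 (9α,13-epoxy-14,15-dinorlabda-7,13(16)-diene).
- Forward step: dichloroketene, from trichloroacetyl chloride and zinc–copper couple, would add across C13=C16 to give the spiro dichlorocyclobutanone A2. Baeyer–Villiger oxidation (migration of the CH2 carbon C16 rather than the CCl2 carbon) and reductive dechlorination would then give the lactone.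
- In favour: ketene (2+2) additions to enol ethers are fast and their regiochemistry (CCl2 carbon to the oxygen-bearing carbon) is dependable. The quaternary C13 is made irreversibly with two C–C bonds at once. No second hydroxyl can compete, because C8 is still an alkene carbon.
- Against: the face of the enol ether is selected only by the distant decalin. The stereochemical information in A2 rests solely on the difference between CCl2 and CH2, so ring expansion must precede dechlorination or C13 stops being stereogenic. A1 is an acid-labile 2-methylenetetrahydrofuran that must survive the zinc salts. A2 still lacks both ring B oxygens; they would have to be added to the C7=C8 alkene on the face syn to the C10 methyl to give the 8β-hydroxyl, against the usual α-face preference.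
- Comparison: on C13 the two plans are equal, both being substrate-controlled. Alternative 1 is the better on irreversibility of the ring D construction. In mechanism it replaces a reversible polar conjugate addition by a kinetically controlled cycloaddition. In structure it leaves the harder C8 problem unsolved. In step economy it needs three operations for ring D plus a separate oxidation sequence on ring B, so it would be longer.

Alternative 2: The cut is the O–C9 bond of ring C. It leads back to the C8,C9 silyl enol ether A3, which carries a complete side chain with the C13 tertiary alcohol and silyl-protected C15 and C16 hydroxyls.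
- Forward step: anodic oxidation (carbon anode, LiClO4, 2,6-lutidine, methanol) would turn the enol ether into a radical cation that the C13 hydroxyl traps at C9 (5-exo). A second electron transfer and loss of silicon would return the C8 ketone in A4.
- In favour: C13 is made before ring closure in an acyclic fragment, where a reagent can set it. The one centre that the chosen plan leaves to the substrate is thereby secured; on this point the alternative is the better. The umpolung forms the hindered C9–O bond without a leaving group. A4 keeps the C8 ketone for the same C7 oxidation and methyl addition used in the chosen plan.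
- Against: A3 needs a regiodefined tetrasubstituted enol ether, although enolisation of a 9-alkyl-8-ketone toward C7 is easier. A tertiary alcohol must attack a fully substituted radical-cation carbon next to the quaternary C10, in competition with methanol and with proton loss. The side chain needs its own asymmetric synthesis. The two silyl ethers must later be told apart so that only C15 is oxidised.
- Comparison: in structure both plans should place the C9 oxygen on the α face for the same reason (approach opposite the C10 methyl), an equal point. In mechanism the alternative relies on radical-cation chemistry and an electrochemical set-up, where the chosen plan uses polar two-electron steps. In step economy it is convergent but pays for the side-chain synthesis and the late diol differentiation, and would come out longer.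

Alternative 3: The cut is C13–C14 of ring D. It leads back to the diazoacetate A5 of a 13-hydroxymethyl tetrahydrofuran that already carries the finished ring B (8-O-trimethylsilyl, 7-oxo).
- Forward step: Rh2(OAc)4 would decompose A5, and the rhodium carbenoid would insert into the tertiary C13–H bond next to the ring oxygen (1,5-insertion, retention) to give A6, the trimethylsilyl ether of the target.
- In favour: the insertion is stereospecific and irreversible. The C–H bond is tertiary and activated by the adjacent oxygen. A6 is one desilylation from the target, the most convergent end game of the four; on this point it is better than the chosen plan.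
- Against: the configuration at C13 is only transferred, not created, so the problem moves back to making the C13–H centre of the tetrahydrofuran, again under substrate control. The ring oxygen can intercept the carbenoid as an oxonium ylide, and C12–H insertion and carbene dimerisation compete. The C8 hydroxyl must be silylated to prevent O–H insertion. Preparing A5 adds operations on a late intermediate.
- Comparison: in structure the alternative equals the chosen plan on C13 (neither sets it by a reagent) and is the better in never exposing the product to a reversible closure. In mechanism it replaces a catalytic base-mediated conjugate addition by a carbenoid insertion with more possible side paths. In step economy it would need at least three more steps once ring C is in place, so the chosen plan is shorter.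

Key step: step 2

Remarks on the chemistry (assumptions):
- Labdane numbering (C1–C20) is used for positions in all intermediates.
- The (R) enantiomer of 2'-methoxy-1,1'-binaphthalen-2-ol is assumed to give the (5S,10S) series; if the sense is opposite for this substrate, the (S) ligand is used.
- The C7 carbinol in 10–12 and 14–16 is drawn as the 7β (equatorial) epimer; its configuration is immaterial because C7 ends as the ketone.

## Route

Step 1
Reactants: 1 ethyl acetoacetate; 2 geranyl bromide, (2E)-1-bromo-3,7-dimethylocta-2,6-diene
Product: 4 ethyl (6E)-7,11-dimethyl-3-oxododeca-6,10-dienoate, via acetoacetate dianion 3 (not isolated)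
Conditions: NaH, THF, 0 °C; n-BuLi, 0 °C; then 2, 0 °C → rt; 1 M HCl
Reagents that add atoms: none
Why: Successive deprotonation at the central and then the terminal carbon gives the dianion, whose more basic terminal carbanion displaces the allylic bromide (dianion γ-alkylation of a β-keto ester, SN2); the E alkene of 2 is untouched and no stereocentre is formed.

Step 2
Reactants: 4 ethyl (6E)-7,11-dimethyl-3-oxododeca-6,10-dienoate
Product: 5 ethyl (1R,4aS,8aS)-5,5,8a-trimethyl-2-oxodecahydronaphthalene-1-carboxylate
Conditions: SnCl4 (2.0 equiv), (R)-2'-methoxy-1,1'-binaphthalen-2-ol (1.1 equiv), toluene, −78 °C, 2–3 d; then −78 → −20 °C; H2O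
Reagents that add atoms: none
Why: Proposed new method: the tin-bound phenol of the chiral complex transfers its proton to C3 of the terminal alkene, the C4 cation is attacked by the C5=C10 alkene (6-endo-trig, ring A) and the C10 cation is captured at C9 by the tin-chelated enol of the β-keto ester (6-endo-trig, ring B); the closest known reaction types are the SnCl4-promoted racemic cyclisation of this class of polyene β-keto esters and the enantioselective cyclisation of geranyl and homogeranyl arenes and alcohols by the same chiral proton source, combined here on a chelating terminator. The configuration at C5 is fixed by which chair fold reacts inside the binaphthyl pocket during the concerted protonation and first closure (ligand control). C10 follows from the chair–chair fold of the E alkene, which gives the trans ring fusion, and C9 from the equatorial placement of the ester, which can also equilibrate through the enol. The ester confines enolisation to C9, so only one ring B regioisomer can form, and the chelated enol favours C- over O-alkylation. Two equivalents of SnCl4 are used because the β-dicarbonyl binds one. The needed selectivity is enantioselection at the initiation, and the threat to it is an achiral proton leaking from the tin chelate, which is why the reaction is run cold in toluene. Monocyclic material that has lost a proton should close in the same flask on warming, diastereoselectively with respect to C5.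

Step 3
Reactants: 5 ethyl (1R,4aS,8aS)-5,5,8a-trimethyl-2-oxodecahydronaphthalene-1-carboxylate
Product: 6 ethyl (1S,4aS,8aS)-1-hydroxy-5,5,8a-trimethyl-2-oxodecahydronaphthalene-1-carboxylate
Conditions: KN(SiMe3)2, THF, −78 °C; 2-(phenylsulfonyl)-3-phenyloxaziridine, −78 → 0 °C; aq. NH4Cl
Reagents that add atoms: 2-(phenylsulfonyl)-3-phenyloxaziridine, O=S(=O)(c1ccccc1)N1OC1c1ccccc1
Why: Electrophilic hydroxylation of the potassium enolate of the β-keto ester at C9 by the N-sulfonyloxaziridine; the oxidant approaches opposite the axial C10 methyl, so the new hydroxyl is 9α (axial) and the ester stays β.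

Step 4
Reactants: 6 ethyl (1S,4aS,8aS)-1-hydroxy-5,5,8a-trimethyl-2-oxodecahydronaphthalene-1-carboxylate
Product: 7 ethyl (1S,4aS,8aS)-5,5,8a-trimethyl-1,2-bis(triethylsilyloxy)-1,4,4a,5,6,7,8,8a-octahydronaphthalene-1-carboxylate
Conditions: Et3SiOTf (3 equiv), Et3N, CH2Cl2, 0 °C → rt
Reagents that add atoms: triethylsilyl trifluoromethanesulfonate, CC[Si](CC)(CC)OS(=O)(=O)C(F)(F)F
Why: Silyl triflate and amine silylate the tertiary hydroxyl and convert the ketone into its silyl enol ether (soft enolisation), which can only form toward C7 because C9 is quaternary; the enol ether masks the ketone for the next two steps and avoids strong base that could cause retro-Claisen cleavage or a ketol shift.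

Step 5
Reactants: 7 ethyl (1S,4aS,8aS)-5,5,8a-trimethyl-1,2-bis(triethylsilyloxy)-1,4,4a,5,6,7,8,8a-octahydronaphthalene-1-carboxylate
Product: 8 (1S,4aS,8aS)-5,5,8a-trimethyl-1,2-bis(triethylsilyloxy)-1,4,4a,5,6,7,8,8a-octahydronaphthalene-1-carbaldehyde
Conditions: i-Bu2AlH, CH2Cl2, −78 °C; MeOH; aq. potassium sodium tartrate
Reagents that add atoms: none
Why: Partial reduction of an α-silyloxy ester by i-Bu2AlH at low temperature should stop at the aldehyde, because the hindered, chelated aluminium hemiacetal collapses only on work-up; silyl ether and silyl enol ether are inert to the hydride.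

Step 6
Reactants: 8 (1S,4aS,8aS)-5,5,8a-trimethyl-1,2-bis(triethylsilyloxy)-1,4,4a,5,6,7,8,8a-octahydronaphthalene-1-carbaldehyde
Product: 9 (1S,4aS,8aS)-1-ethenyl-5,5,8a-trimethyl-1,2-bis(triethylsilyloxy)-1,4,4a,5,6,7,8,8a-octahydronaphthalene
Conditions: Ph3PCH3Br, KN(SiMe3)2, THF, 0 °C; then 8, 0 °C → rt
Reagents that add atoms: methyltriphenylphosphonium bromide, C[P+](c1ccccc1)(c1ccccc1)c1ccccc1.[Br-]
Why: Wittig methylenation of a non-enolisable aldehyde by the smallest ylide; with C8 masked as the enol ether there is no β-hydroxy or β-keto aldehyde that could fragment under the basic conditions.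

Step 7
Reactants: 9 (1S,4aS,8aS)-1-ethenyl-5,5,8a-trimethyl-1,2-bis(triethylsilyloxy)-1,4,4a,5,6,7,8,8a-octahydronaphthalene
Product: 11 (1S,3S,4aS,8aS)-1-ethenyl-1,3-dihydroxy-5,5,8a-trimethyloctahydronaphthalen-2(1H)-one, via bis-silyl ketol 10 (not isolated)
Conditions: mCPBA, NaHCO3, CH2Cl2, −20 → 0 °C; then HF·pyridine, THF, 0 °C → rt
Reagents that add atoms: 3-chloroperoxybenzoic acid, O=C(OO)c1cccc(Cl)c1
Why: Rubottom oxidation: the electron-rich silyl enol ether is epoxidised far faster than the monosubstituted vinyl group, and ring opening with silyl migration gives the 7-silyloxy-8-ketone 10, from which fluoride removes both silyl groups. The C7 oxygen is expected on the β face (away from the axial 9α-silyloxy group, equatorial after any equilibration), but this centre is oxidised later, so its configuration does not matter.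

Step 8
Reactants: 11 (1S,3S,4aS,8aS)-1-ethenyl-1,3-dihydroxy-5,5,8a-trimethyloctahydronaphthalen-2(1H)-one
Product: 12 (1S,2S,3S,4aS,8aS)-1-ethenyl-2,5,5,8a-tetramethyldecahydronaphthalene-1,2,3-triol
Conditions: MeMgBr (5 equiv), CeCl3, THF, −78 → 0 °C; aq. NH4Cl
Reagents that add atoms: methylmagnesium bromide, C[Mg]Br
Why: 1,2-Addition of the methyl organometallic to the C8 ketone, with CeCl3 to suppress enolisation; attack on the β face is blocked by the 1,3-diaxial C10 methyl and the metal alkoxide on the 9α oxygen should direct delivery to the α face, so the methyl enters α (equatorial) and the hydroxyl becomes 8β (axial). No other carbonyl is present, which is why C11 was converted first.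

Step 9
Reactants: 12 (1S,2S,3S,4aS,8aS)-1-ethenyl-2,5,5,8a-tetramethyldecahydronaphthalene-1,2,3-triol; 13 4-bromofuran-2(5H)-one
Product: 15 4-{2-[(1S,2S,3S,4aS,8aS)-1,2,3-trihydroxy-2,5,5,8a-tetramethyldecahydronaphthalen-1-yl]ethyl}furan-2(5H)-one, via B-alkyl-9-BBN adduct 14 (not isolated)
Conditions: 9-BBN (5 equiv), THF, rt → 50 °C; then 13, Pd(dppf)Cl2 (5 mol %), AsPh3, K3PO4, H2O, DMF, rt
Reagents that add atoms: none
Why: Hydroboration with 9-BBN places boron on the terminal carbon C12 (the excess covers the hydroxyls), and B-alkyl Suzuki–Miyaura coupling with the vinylic bromide 13 forms C12–C13; oxidative addition to the β-bromo enoate is easy, and phosphate base at room temperature should spare the butenolide. No stereocentre is formed; any 16 formed already here is carried into step 10.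

Step 10
Reactants: 15 4-{2-[(1S,2S,3S,4aS,8aS)-1,2,3-trihydroxy-2,5,5,8a-tetramethyldecahydronaphthalen-1-yl]ethyl}furan-2(5H)-one
Product: 16 (5S,7S,8S,9S,10S,13S)-9α,13-epoxy-7β,8β-dihydroxylabdan-15,16-olide
Conditions: DBU (0.2 equiv), CH2Cl2, rt
Reagents that add atoms: none
Why: Base-catalysed intramolecular oxa-Michael addition: the 9α-hydroxyl adds to C13, the β-carbon of the butenolide, in a 5-exo-trig closure that forms ring C and the spiro centre. The addition is reversible, so C13 is set by the substrate under thermodynamic control; the 13S isomer may have to be separated from its epimer, which can be re-equilibrated.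

Step 11
Reactants: 16 (5S,7S,8S,9S,10S,13S)-9α,13-epoxy-7β,8β-dihydroxylabdan-15,16-olide
Product: 17 CNP0208728.2, (5S,8R,9S,10S,13S)-9α,13-epoxy-8β-hydroxy-7-oxolabdan-15,16-olide
Conditions: IBX, DMSO, rt
Reagents that add atoms: none
Why: 2-Iodoxybenzoic acid oxidises the secondary C7 alcohol to the ketone and converts 1,2-diols into α-hydroxy ketones without C–C cleavage; the neutral conditions spare the tertiary ketol and the β-alkoxy lactone, and no stereocentre is touched.

## Compound list

1 | ethyl acetoacetate (ethyl 3-oxobutanoate) | CCOC(=O)CC(C)=O | starting material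
2 | geranyl bromide, (2E)-1-bromo-3,7-dimethylocta-2,6-diene | CC(C)=CCC/C(C)=C/CBr | starting material
3 | acetoacetate dianion (sodium lithium salt) | C=C([O-])C=C([O-])OCC.[Na+].[Li+] | intermediate (not isolated)
4 | ethyl (6E)-7,11-dimethyl-3-oxododeca-6,10-dienoate | CC(C)=CCC/C(C)=C/CCC(=O)CC(=O)OCC | intermediate
5 | ethyl (1R,4aS,8aS)-5,5,8a-trimethyl-2-oxodecahydronaphthalene-1-carboxylate (8-oxo, 9β-ester) | CC1(C)CCC[C@@]2(C)[C@H]1CCC(=O)[C@@H]2C(=O)OCC | intermediate
6 | ethyl (1S,4aS,8aS)-1-hydroxy-5,5,8a-trimethyl-2-oxodecahydronaphthalene-1-carboxylate (9α-OH) | CC1(C)CCC[C@@]2(C)[C@H]1CCC(=O)[C@]2(O)C(=O)OCC | intermediate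
7 | ethyl (1S,4aS,8aS)-5,5,8a-trimethyl-1,2-bis(triethylsilyloxy)-1,4,4a,5,6,7,8,8a-octahydronaphthalene-1-carboxylate | CC1(C)CCC[C@@]2(C)[C@H]1CC=C(O[Si](CC)(CC)CC)[C@]2(O[Si](CC)(CC)CC)C(=O)OCC | intermediate
8 | (1S,4aS,8aS)-5,5,8a-trimethyl-1,2-bis(triethylsilyloxy)-1,4,4a,5,6,7,8,8a-octahydronaphthalene-1-carbaldehyde | CC1(C)CCC[C@@]2(C)[C@H]1CC=C(O[Si](CC)(CC)CC)[C@]2(O[Si](CC)(CC)CC)C=O | intermediate
9 | (1S,4aS,8aS)-1-ethenyl-5,5,8a-trimethyl-1,2-bis(triethylsilyloxy)-1,4,4a,5,6,7,8,8a-octahydronaphthalene | CC1(C)CCC[C@@]2(C)[C@H]1CC=C(O[Si](CC)(CC)CC)[C@]2(O[Si](CC)(CC)CC)C=C | intermediate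
10 | (1S,3S,4aS,8aS)-1-ethenyl-5,5,8a-trimethyl-1,3-bis(triethylsilyloxy)octahydronaphthalen-2(1H)-one | CC1(C)CCC[C@@]2(C)[C@H]1C[C@H](O[Si](CC)(CC)CC)C(=O)[C@]2(O[Si](CC)(CC)CC)C=C | intermediate (not isolated)
11 | (1S,3S,4aS,8aS)-1-ethenyl-1,3-dihydroxy-5,5,8a-trimethyloctahydronaphthalen-2(1H)-one | CC1(C)CCC[C@@]2(C)[C@H]1C[C@H](O)C(=O)[C@]2(O)C=C | intermediate
12 | (1S,2S,3S,4aS,8aS)-1-ethenyl-2,5,5,8a-tetramethyldecahydronaphthalene-1,2,3-triol | CC1(C)CCC[C@@]2(C)[C@H]1C[C@H](O)[C@](C)(O)[C@]2(O)C=C | intermediate
13 | 4-bromofuran-2(5H)-one | O=C1C=C(Br)CO1 | starting material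
14 | 9-{2-[(1S,2S,3S,4aS,8aS)-1,2,3-trihydroxy-2,5,5,8a-tetramethyldecahydronaphthalen-1-yl]ethyl}-9-borabicyclo[3.3.1]nonane | CC1(C)CCC[C@@]2(C)[C@H]1C[C@H](O)[C@](C)(O)[C@]2(O)CCB1C2CCCC1CCC2 | intermediate (not isolated)
15 | 4-{2-[(1S,2S,3S,4aS,8aS)-1,2,3-trihydroxy-2,5,5,8a-tetramethyldecahydronaphthalen-1-yl]ethyl}furan-2(5H)-one | CC1(C)CCC[C@@]2(C)[C@H]1C[C@H](O)[C@](C)(O)[C@]2(O)CCC1=CC(=O)OC1 | intermediate
16 | (5S,7S,8S,9S,10S,13S)-9α,13-epoxy-7β,8β-dihydroxylabdan-15,16-olide | CC1(C)CCC[C@@]2(C)[C@H]1C[C@H](O)[C@](C)(O)[C@]21CC[C@]2(COC(=O)C2)O1 | intermediate
17 | CNP0208728.2, (5S,8R,9S,10S,13S)-9α,13-epoxy-8β-hydroxy-7-oxolabdan-15,16-olide | CC1(C)CCC[C@@]2(C)[C@H]1CC(=O)[C@](C)(O)[C@]21CC[C@]2(COC(=O)C2)O1 | target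

## Step count and least certain steps

Total step count: 11. Longest linear sequence: 11 steps (1 and 2 to 17); 13 enters in step 9.

Step 2 (key step, carries the label). Most likely failure: loss of enantiocontrol. The β-dicarbonyl chelates tin and can release an achiral proton, which starts a racemic background cyclisation; the reaction may also stop after ring A.
Fallback, known chemistry, from 4 back to 5:
- 4 is cyclised with SnCl4 alone (CH2Cl2, 0 °C → rt), the established racemic protocol. This gives 5 together with its mirror image, ethyl (1S,4aR,8aR)-5,5,8a-trimethyl-2-oxodecahydronaphthalene-1-carboxylate F1.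
- Heating the racemate with (−)-menthol and catalytic 4-(dimethylamino)pyridine in toluene, with removal of ethanol, exchanges the ester through the acylketene. This gives the menthyl ester of the wanted acid, (1R,2S,5R)-2-isopropyl-5-methylcyclohexyl (1R,4aS,8aS)-5,5,8a-trimethyl-2-oxodecahydronaphthalene-1-carboxylate F2, and its diastereomer, the (1S,4aR,8aR) menthyl ester F3.
- These are separated by crystallisation or chromatography. F2 is returned to 5 with Ti(OEt)4 in boiling ethanol.

Step 10. Most likely failure: poor facial selectivity at C13, because the reversible closure is steered only by the remote decalin; competing 6-exo closure through the 8β-hydroxyl is the second concern.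
Fallback, from 15 back to 16:
- The cis 7β,8β-diol is tied up with 2,2-dimethoxypropane and pyridinium p-toluenesulfonate as the acetonide, 4-{2-[(7β,8β-isopropylidenedioxy)-9α-hydroxy decalinyl]ethyl}furan-2(5H)-one F4, so that only the 9α-hydroxyl is free.
- DBU then closes ring C to the spiro acetonide F5.
- Aqueous acetic acid releases 16.
- The closure stays reversible, so material of the wrong C13 configuration can be separated at the acetonide stage and returned to the equilibrium.

Step 8. Most likely failure: methyl delivery to the wrong face of the C8 carbonyl, because the axial 9α-oxygen crowds the α face while the C10 methyl crowds the β face; enolisation of the α-hydroxy ketone is the second concern.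
Fallback, from 11 back to 12:
- Corey–Chaykovsky reaction with dimethylsulfoxonium methylide (Me3S(O)I, NaH, DMSO). Its addition is reversible and should place the new carbon equatorial, giving the 8β,17-epoxide F6.
- LiEt3BH opens F6 at the primary carbon to give 12.

Step 9. Most likely failure: base-induced decomposition of the bromobutenolide or of the product during the coupling, or slow hydroboration of the vinyl group next to the quaternary C9.
Fallback, from 12 back to 15:
- The same borane 14 is coupled with 3-bromofuran (Pd(dppf)Cl2, K3PO4), a base-stable partner, to give the 3-alkylfuran F7.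
- Photooxygenation with singlet oxygen (O2, rose bengal, light, N,N-diisopropylethylamine, CH2Cl2, −78 °C) converts the furan regioselectively into the γ-hydroxybutenolide F8.
- NaBH4 reduces F8 to 15.

Step 5. Most likely failure: incomplete reduction of the very hindered ester at low temperature, or over-reduction once the mixture is warmed.
Fallback, from 7 back to 8:
- LiAlH4 in ether reduces the ester fully to the primary alcohol F9.
- Parikh–Doering oxidation (SO3·pyridine, DMSO, Et3N) gives 8.

## Further compounds

F1 | step 2 | ethyl (1S,4aR,8aR)-5,5,8a-trimethyl-2-oxodecahydronaphthalene-1-carboxylate (mirror image of 5) | CC1(C)CCC[C@]2(C)[C@@H]1CCC(=O)[C@H]2C(=O)OCC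
F2 | step 2 | (1R,2S,5R)-2-isopropyl-5-methylcyclohexyl (1R,4aS,8aS)-5,5,8a-trimethyl-2-oxodecahydronaphthalene-1-carboxylate | CC1(C)CCC[C@@]2(C)[C@H]1CCC(=O)[C@@H]2C(=O)O[C@@H]1C[C@H](C)CC[C@H]1C(C)C
F3 | step 2 | (1R,2S,5R)-2-isopropyl-5-methylcyclohexyl (1S,4aR,8aR)-5,5,8a-trimethyl-2-oxodecahydronaphthalene-1-carboxylate | CC1(C)CCC[C@]2(C)[C@@H]1CCC(=O)[C@H]2C(=O)O[C@@H]1C[C@H](C)CC[C@H]1C(C)C
F4 | step 10 | 7β,8β-O-isopropylidene derivative of 15 (9α-hydroxyl free) | CC1(C)CCC[C@@]2(C)[C@H]1C[C@@H]3OC(C)(C)O[C@]3(C)[C@]2(O)CCC1=CC(=O)OC1
F5 | step 10 | 7β,8β-O-isopropylidene derivative of 16 | CC1(C)CCC[C@@]2(C)[C@H]1C[C@@H]3OC(C)(C)O[C@]3(C)[C@]21CC[C@]2(COC(=O)C2)O1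
F6 | step 8 | 8β,17-epoxide: 9β-ethenyl-7β,9-dihydroxy decalin with spiro-oxirane at C8 (oxygen β, CH2 α) | CC1(C)CCC[C@@]2(C)[C@H]1C[C@H](O)[C@@]1(CO1)[C@]2(O)C=C
F7 | step 9 | (1S,2S,3S,4aS,8aS)-1-[2-(furan-3-yl)ethyl]-2,5,5,8a-tetramethyldecahydronaphthalene-1,2,3-triol | CC1(C)CCC[C@@]2(C)[C@H]1C[C@H](O)[C@](C)(O)[C@]2(O)CCc1ccoc1
F8 | step 9 | 5-hydroxy-4-{2-[(1S,2S,3S,4aS,8aS)-1,2,3-trihydroxy-2,5,5,8a-tetramethyldecahydronaphthalen-1-yl]ethyl}furan-2(5H)-one (both hemiacetal epimers) | CC1(C)CCC[C@@]2(C)[C@H]1C[C@H](O)[C@](C)(O)[C@]2(O)CCC1=CC(=O)OC1O
F9 | step 5 | [(1R,4aS,8aS)-5,5,8a-trimethyl-1,2-bis(triethylsilyloxy)-1,4,4a,5,6,7,8,8a-octahydronaphthalen-1-yl]methanol | CC1(C)CCC[C@@]2(C)[C@H]1CC=C(O[Si](CC)(CC)CC)[C@]2(O[Si](CC)(CC)CC)CO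
A1 | alternative 1 | 9α,13-epoxy-14,15-dinorlabda-7,13(16)-diene (13-methylene tetrahydrofuran) | CC1(C)CCC[C@@]2(C)[C@H]1CC=C(C)[C@]21CCC(=C)O1
A2 | alternative 1 | spiro 2,2-dichlorocyclobutanone on C13 (CCl2 = C14, C=O = C15, CH2 = C16) | CC1(C)CCC[C@@]2(C)[C@H]1CC=C(C)[C@]21CC[C@]2(CC(=O)C2(Cl)Cl)O1
A3 | alternative 2 | 8-(trimethylsilyloxy)-17-norlabd-8-ene-13,15,16-triol 15,16-bis(tert-butyldimethylsilyl) ether | CC1(C)CCC[C@@]2(C)[C@H]1CCC(O[Si](C)(C)C)=C2CC[C@@](O)(CO[Si](C)(C)C(C)(C)C)CCO[Si](C)(C)C(C)(C)C
A4 | alternative 2 | 9α,13-epoxy-17-norlabdan-8-one 15,16-bis(tert-butyldimethylsilyl) ether | CC1(C)CCC[C@@]2(C)[C@H]1CCC(=O)[C@]21CC[C@@](CO[Si](C)(C)C(C)(C)C)(CCO[Si](C)(C)C(C)(C)C)O1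
A5 | alternative 3 | diazoacetate of 9α,13-epoxy-16-hydroxy-8β-(trimethylsilyloxy)-14,15-dinorlabdan-7-one | CC1(C)CCC[C@@]2(C)[C@H]1CC(=O)[C@](C)(O[Si](C)(C)C)[C@]21CC[C@H](COC(=O)C=[N+]=[N-])O1
A6 | alternative 3 | 8-O-trimethylsilyl ether of CNP0208728.2 | CC1(C)CCC[C@@]2(C)[C@H]1CC(=O)[C@](C)(O[Si](C)(C)C)[C@]21CC[C@]2(COC(=O)C2)O1
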